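**Assumption:** the target SMILES has no stereogenic element (the molecule is achiral), so "single enantiomer" means the constitution as drawn and no stereocontrol step is needed.

**Retrosynthetic overview**
- The target is traced back, by O-debenzylation and a radical C2–H alkylation with •CH2CO2Me, to 6-aryl-4,7-dimethoxy-3-methylbenzofuran; the acetate arm goes on last, at the only free furan carbon.
- Key step: a Dötz benzannulation builds the central benzene ring from a 3-furyl methoxycarbene chromium complex (C3a, C7a, C4–OMe), one CO ligand (C7–OH) and 4-(benzyloxy)phenylacetylene (C5–H, C6–aryl). This replaces the usual Suzuki biaryl coupling plus phenol O-alkylation/cyclodehydration.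
- The carbene complex comes from 3-bromo-4-methylfuran, made from 3,4-dibromofuran by two successive Br/Li exchanges.
- Ring order: the furan ring is bought, the benzene ring is formed second by benzannulation, and the hydroxyphenyl ring arrives intact on the alkyne.

**Route**

Step 1
Reactants: 1 3,4-dibromofuran
Product: 3 3-bromo-4-methylfuran, via (4-bromofuran-3-yl)lithium 2 (not isolated)
Conditions: n-BuLi (1.0 equiv), THF, −78 °C, 30 min; then MeI, −78 °C → rt
Reagents that add atoms: iodomethane CI
Why: Bromine–lithium exchange (halogen–metal exchange) on one of the two equivalent C–Br bonds is fast at −78 °C, where the 3-furyllithium does not isomerise to a 2-lithio species, and SN2 methylation by MeI then gives the monobromide.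

Step 2
Reactants: 3 3-bromo-4-methylfuran
Product: 6 pentacarbonyl[methoxy(4-methylfuran-3-yl)methylidene]chromium, via (4-methylfuran-3-yl)lithium 4 (not isolated), via lithium acylchromate 5 (not isolated)
Conditions: n-BuLi, Et2O, −78 °C; Cr(CO)6, −78 → 0 °C; then Me3OBF4, CH2Cl2, 0 °C → rt
Reagents that add atoms: chromium hexacarbonyl O=C=[Cr](=C=O)(=C=O)(=C=O)(=C=O)=C=O; trimethyloxonium tetrafluoroborate C[O+](C)C.F[B-](F)(F)F
Why: Fischer carbene synthesis, in which a second bromine–lithium exchange gives the 3-furyllithium, this adds to a CO ligand of Cr(CO)6 to form the acylchromate, and O-alkylation with the Meerwein salt delivers the methoxycarbene complex.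

Step 3
Reactants: 6 pentacarbonyl[methoxy(4-methylfuran-3-yl)methylidene]chromium; 7 1-(benzyloxy)-4-ethynylbenzene
Product: 9 6-[4-(benzyloxy)phenyl]-4-methoxy-3-methyl-1-benzofuran-7-ol, via arene tricarbonylchromium complex 8 (not isolated)
Conditions: 7 (1.5 equiv), THF (0.05 M), 55 °C, Ar, 16 h; then air, MeCN–Et2O, rt
Reagents that add atoms: none
Why: Dötz benzannulation, in which the terminal alkyne inserts into the Cr=C bond with its aryl-bearing carbon next to chromium, CO insertion gives a dienylketene that closes by 6π-electrocyclisation onto furan C2 (the only free carbon beside the carbene carbon) and tautomerises, so the carbene carbon becomes C4–OMe, the alkyne CH becomes C5, the aryl-bearing carbon C6 and the CO carbon C7–OH (larger alkyne substituent ortho to OH, the normal outcome for terminal alkynes), after which air releases the phenol from Cr(CO)3.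

Step 4
Reactants: 9 6-[4-(benzyloxy)phenyl]-4-methoxy-3-methyl-1-benzofuran-7-ol
Product: 10 6-[4-(benzyloxy)phenyl]-4,7-dimethoxy-3-methyl-1-benzofuran
Conditions: MeI, K2CO3, acetone, 56 °C, Ar (crude 9 used directly)
Reagents that add atoms: iodomethane CI
Why: Williamson O-methylation of the only free phenol (the other is masked as its benzyl ether) under mild carbonate conditions that leave the furan and the benzyl ether untouched.

Step 5
Reactants: 10 6-[4-(benzyloxy)phenyl]-4,7-dimethoxy-3-methyl-1-benzofuran
Product: 11 methyl 2-{6-[4-(benzyloxy)phenyl]-4,7-dimethoxy-3-methyl-1-benzofuran-2-yl}acetate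
Conditions: BrCH2CO2Me (3 equiv), fac-Ir(ppy)3 (ppy = 2-phenylpyridinato, 1 mol %), K2HPO4 (2 equiv), DMSO, blue LEDs (450 nm), rt
Reagents that add atoms: methyl bromoacetate COC(=O)CBr
Why: Photoredox homolytic aromatic substitution (radical C–H alkylation of an electron-rich heteroarene), in which the excited iridium photocatalyst reduces the bromoester to the electrophilic •CH2CO2Me radical, this adds to the only unsubstituted furan carbon C2 to give a tertiary benzylic radical, and oxidation followed by deprotonation restores the aromatic benzofuran.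

Step 6
Reactants: 11 methyl 2-{6-[4-(benzyloxy)phenyl]-4,7-dimethoxy-3-methyl-1-benzofuran-2-yl}acetate
Product: 12 phenylcandilide B (methyl 2-[6-(4-hydroxyphenyl)-4,7-dimethoxy-3-methyl-1-benzofuran-2-yl]acetate)
Conditions: H2 (1 atm), Pd/C (10 wt % Pd), EtOAc–MeOH, rt
Reagents that add atoms: none
Why: Catalytic hydrogenolysis over Pd/C cleaves only the benzylic C–O bond, since the methyl ethers, the methyl ester and the tetrasubstituted benzofuran C2=C3 bond are inert at 1 atm H2 and room temperature.

**Compound list**

1 | 3,4-dibromofuran | Brc1cocc1Br | starting material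
2 | (4-bromofuran-3-yl)lithium | [Li]c1cocc1Br | intermediate
3 | 3-bromo-4-methylfuran | Cc1cocc1Br | intermediate
4 | (4-methylfuran-3-yl)lithium | [Li]c1cocc1C | intermediate
5 | lithium pentacarbonyl[(4-methylfuran-3-yl)(oxido)methylidene]chromate (lithium acylchromate) | [Li+].[O-]C(c1cocc1C)=[Cr](=C=O)(=C=O)(=C=O)(=C=O)=C=O | intermediate
6 | pentacarbonyl[methoxy(4-methylfuran-3-yl)methylidene]chromium | COC(c1cocc1C)=[Cr](=C=O)(=C=O)(=C=O)(=C=O)=C=O | intermediate
7 | 1-(benzyloxy)-4-ethynylbenzene | C#Cc1ccc(OCc2ccccc2)cc1 | starting material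
8 | tricarbonyl{η6-6-[4-(benzyloxy)phenyl]-4-methoxy-3-methyl-1-benzofuran-7-ol}chromium (η6 bond written as a dot) | COc1cc(-c2ccc(OCc3ccccc3)cc2)c(O)c2occ(C)c12.O=C=[Cr](=C=O)=C=O | intermediate
9 | 6-[4-(benzyloxy)phenyl]-4-methoxy-3-methyl-1-benzofuran-7-ol | COc1cc(-c2ccc(OCc3ccccc3)cc2)c(O)c2occ(C)c12 | intermediate
10 | 6-[4-(benzyloxy)phenyl]-4,7-dimethoxy-3-methyl-1-benzofuran | COc1cc(-c2ccc(OCc3ccccc3)cc2)c(OC)c2occ(C)c12 | intermediate
11 | methyl 2-{6-[4-(benzyloxy)phenyl]-4,7-dimethoxy-3-methyl-1-benzofuran-2-yl}acetate | COC(=O)Cc1oc2c(OC)c(-c3ccc(OCc4ccccc4)cc3)cc(OC)c2c1C | intermediate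
12 | phenylcandilide B, methyl 2-[6-(4-hydroxyphenyl)-4,7-dimethoxy-3-methyl-1-benzofuran-2-yl]acetate (achiral) | COC(=O)Cc1oc2c(OC)c(-c3ccc(O)cc3)cc(OC)c2c1C | target

**Step count and risks**

Total step count: 6. Longest linear sequence: 6 steps (1 → 12); alkyne 7 enters at step 3.

The three steps most likely to fail, each with one fallback:

**Step 3 (Dötz benzannulation).** The risks are non-CO-inserted or two-alkyne by-products and the air sensitivity of phenol 9. The fallback replaces the chromium chemistry by a metal-free Moore–Liebeskind cyclobutenone ring expansion. It sets out from 7 (and from furyllithium 4, made from 3 as in step 2) and comes back at 10. Dichloroketene F1, generated from trichloroacetyl chloride and Zn–Cu couple in Et2O–DME, undergoes [2+2] cycloaddition with 7, the ketene carbonyl carbon bonding to the terminal alkyne carbon, to give 3-[4-(benzyloxy)phenyl]-4,4-dichlorocyclobut-2-en-1-one F2. Furyllithium 4 adds 1,2 to the ketone at −78 °C and aqueous work-up gives 3-[4-(benzyloxy)phenyl]-4,4-dichloro-1-(4-methylfuran-3-yl)cyclobut-2-en-1-ol F3 (racemic; the stereocentre is lost later). Silver-assisted hydrolysis of the allylic gem-dichloride (Ag2CO3, aqueous acetone) unmasks 2-[4-(benzyloxy)phenyl]-4-hydroxy-4-(4-methylfuran-3-yl)cyclobut-2-en-1-one F4; this unmasking is the least secure operation of the fallback. Heating F4 in toluene at 110 °C opens the ring to the dienylketene, which closes by 6π-electrocyclisation on furan C2 and tautomerises to 6-[4-(benzyloxy)phenyl]-3-methyl-1-benzofuran-4,7-diol F5. F5 is methylated on both oxygens under argon (MeI, K2CO3, acetone) to give 10; the regiochemistry is fixed by the cycloaddition.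

**Step 2 (carbene complex formation).** The 3-furyllithium may isomerise or be butylated while it is warmed with poorly soluble Cr(CO)6. The fallback reverses the polarity of the bond formation (nucleophilic metal, electrophilic acyl carbon; Semmelhack–Hegedus route). It sets out from 3 and comes back at 6. Compound 3 is lithiated to 4 as before, quenched at −78 °C with CO2 (instantaneous, so the lithio species is never warmed) and acidified with HCl to give 4-methylfuran-3-carboxylic acid F6. Oxalyl chloride with catalytic DMF in CH2Cl2 gives 4-methylfuran-3-carbonyl chloride F7. Dipotassium pentacarbonylchromate K2Cr(CO)5 F8, prepared from Cr(CO)6 and potassium naphthalenide (KC10H8) in THF at −78 °C, is acylated by F7 to potassium pentacarbonyl[(4-methylfuran-3-yl)(oxido)methylidene]chromate F9. O-Methylation of F9 with Me3OBF4 gives 6.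

**Step 5 (photoredox C–H alkylation).** The risks are low conversion or competing radical attack on the other arenes. The fallback replaces the radical substitution by directed metalation and cross-coupling. It sets out from 10 and comes back at 11. n-BuLi in THF at −78 °C removes the most acidic proton (furan C2–H) to give {6-[4-(benzyloxy)phenyl]-4,7-dimethoxy-3-methyl-1-benzofuran-2-yl}lithium F10. Quenching with I2 gives 6-[4-(benzyloxy)phenyl]-2-iodo-4,7-dimethoxy-3-methyl-1-benzofuran F11. Negishi-type coupling of F11 with the Reformatsky reagent bromo(2-methoxy-2-oxoethyl)zinc F12 (from methyl bromoacetate and Zn dust in THF), catalysed by the zerovalent palladium source Pd2(dba)3 with XPhos in THF at 60 °C, gives 11.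

**Further compounds**

F1 | step 3 | dichloroketene | ClC(Cl)=C=O
F2 | step 3 | 3-[4-(benzyloxy)phenyl]-4,4-dichlorocyclobut-2-en-1-one | O=C1C=C(c2ccc(OCc3ccccc3)cc2)C1(Cl)Cl
F3 | step 3 | 3-[4-(benzyloxy)phenyl]-4,4-dichloro-1-(4-methylfuran-3-yl)cyclobut-2-en-1-ol (racemic) | OC1(c2cocc2C)C=C(c2ccc(OCc3ccccc3)cc2)C1(Cl)Cl
F4 | step 3 | 2-[4-(benzyloxy)phenyl]-4-hydroxy-4-(4-methylfuran-3-yl)cyclobut-2-en-1-one (racemic) | O=C1C(c2ccc(OCc3ccccc3)cc2)=CC1(O)c1cocc1C
F5 | step 3 | 6-[4-(benzyloxy)phenyl]-3-methyl-1-benzofuran-4,7-diol | Cc1coc2c(O)c(-c3ccc(OCc4ccccc4)cc3)cc(O)c12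
F6 | step 2 | 4-methylfuran-3-carboxylic acid | Cc1cocc1C(=O)O
F7 | step 2 | 4-methylfuran-3-carbonyl chloride | Cc1cocc1C(Cl)=O
F8 | step 2 | dipotassium pentacarbonylchromate K2Cr(CO)5 | [K+].[K+].O=C=[Cr-2](=C=O)(=C=O)(=C=O)=C=O
F9 | step 2 | potassium pentacarbonyl[(4-methylfuran-3-yl)(oxido)methylidene]chromate | [K+].[O-]C(c1cocc1C)=[Cr](=C=O)(=C=O)(=C=O)(=C=O)=C=O
F10 | step 5 | {6-[4-(benzyloxy)phenyl]-4,7-dimethoxy-3-methyl-1-benzofuran-2-yl}lithium | COc1cc(-c2ccc(OCc3ccccc3)cc2)c(OC)c2oc([Li])c(C)c12
F11 | step 5 | 6-[4-(benzyloxy)phenyl]-2-iodo-4,7-dimethoxy-3-methyl-1-benzofuran | COc1cc(-c2ccc(OCc3ccccc3)cc2)c(OC)c2oc(I)c(C)c12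
F12 | step 5 | bromo(2-methoxy-2-oxoethyl)zinc | COC(=O)C[Zn]Br
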